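**Retrosynthetic overview**
1. The last step is only O-desilylation of the phenol; the key step delivers everything else of the target.
2. Key disconnection: the dihydrofuran ring (O1–C2–C3–C3a–C7a), both stereocentres, the C3 ester bond and the isopropenyl group go back in one operation to the pyran ring of a flat 2,2-dimethyl-2H-chromene (silylated eupatoriochromene) and the Z acid, carried as the ligands of a lactate-derived chiral aryl-λ3-iodane. The sequence is face-selective C3–I/C4–O addition, 1,2-shift of the ring oxygen (six-membered to five-membered ring) and loss of a methyl proton.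
3. Enabling feature (chromene numbering): the ring oxygen O1 is β to C3 and bound to a C2 carrying two methyl groups. A nucleofuge on C3 antiperiplanar to C2–O1 lets O1 migrate to C3; C2 becomes a tertiary cation and ends as the isopropenyl carbon, and the same methyl groups hold the C4 ester equatorial, away from the rear of C3.
4. Ring order: benzene ring bought (2,4-dihydroxyacetophenone); pyran ring by C5 iodination, Heck reaction with 2-methylbut-3-en-2-ol and cyclodehydration; furan ring from the pyran ring in the key step.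
5. Side pieces: Z acid from crotonaldehyde (α-iodination, reduction, hydroxycarbonylation with retention, acetylation); iodane from 2-iodoresorcinol and two molecules of methyl (S)-lactate (double Mitsunobu etherification), then oxidation at iodine and exchange of both acetate ligands for the Z acid.

Key step: step 12

Assumption: the (R,R)-lactate aryl-λ3-iodane is taken to deliver iodine to the C3 face of the silylated chromene that leads to the 3S adduct; should the sense prove opposite, the mirror-image reagent from methyl (R)-lactate would be used with no other change.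

**Step 1**
Reactants: 1 1-(2,4-dihydroxyphenyl)ethan-1-one
Product: 2 1-(2,4-dihydroxy-5-iodophenyl)ethan-1-one
Conditions: ICl (1.05 equiv), AcOH, 20 °C
Reagents that add atoms: iodine monochloride, ClI
Why: Electrophilic aromatic iodination should go to C5, which is para to the chelated 2-hydroxyl, ortho to the 4-hydroxyl and less hindered than C3 between the two oxygens.

**Step 2**
Reactants: 2 1-(2,4-dihydroxy-5-iodophenyl)ethan-1-one; 3 2-methylbut-3-en-2-ol
Product: 4 1-{2,4-dihydroxy-5-[(1E)-3-hydroxy-3-methylbut-1-en-1-yl]phenyl}ethan-1-one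
Conditions: Pd(OAc)2 (5 mol%), Bu4NCl, NaHCO3, DMF, 80 °C
Reagents that add atoms: none
Why: Mizoroki–Heck reaction of the aryl iodide (zerovalent palladium formed in situ) with the terminal alkene; β-hydride elimination can only give the E styrene because the carbinol carbon is quaternary.

**Step 3**
Reactants: 4 1-{2,4-dihydroxy-5-[(1E)-3-hydroxy-3-methylbut-1-en-1-yl]phenyl}ethan-1-one
Product: 5 1-(7-hydroxy-2,2-dimethyl-2H-chromen-6-yl)ethan-1-one (eupatoriochromene)
Conditions: PPTS (10 mol%), toluene, 80 °C
Reagents that add atoms: none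
Why: Acid-catalysed cyclodehydration (ortho-quinone methide formation, then oxa-6π electrocyclisation) should close the pyran ring through the only hydroxyl ortho to the side chain.

**Step 4**
Reactants: 5 1-(7-hydroxy-2,2-dimethyl-2H-chromen-6-yl)ethan-1-one
Product: 6 1-{7-[(tert-butyldimethylsilyl)oxy]-2,2-dimethyl-2H-chromen-6-yl}ethan-1-one
Conditions: TBSCl, imidazole, DMAP (cat.), DMF, 40 °C
Reagents that add atoms: tert-butyldimethylsilyl chloride, CC(C)(C)[Si](C)(C)Cl
Why: O-Silylation of the only hydroxyl masks the phenol against the trivalent iodine oxidant of step 12 and can be undone with fluoride in the presence of the esters.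

**Step 5**
Reactants: 7 (E)-but-2-enal (crotonaldehyde)
Product: 8 (Z)-2-iodobut-2-enal
Conditions: I2, K2CO3, DMAP (20 mol%), THF–H2O (1:1), 20 °C
Reagents that add atoms: iodine, II
Why: Amine-catalysed α-iodination of the enal (conjugate addition of DMAP, iodination of the enolate, elimination) should give the thermodynamic Z isomer with iodine cis to the methyl group.

**Step 6**
Reactants: 8 (Z)-2-iodobut-2-enal
Product: 9 (Z)-2-iodobut-2-en-1-ol
Conditions: NaBH4, MeOH, 0 °C
Reagents that add atoms: none
Why: Borohydride 1,2-reduction of the aldehyde leaves the vinyl iodide and its geometry untouched.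

**Step 7**
Reactants: 9 (Z)-2-iodobut-2-en-1-ol
Product: 10 (Z)-2-(hydroxymethyl)but-2-enoic acid
Conditions: PdCl2(PPh3)2 (3 mol%), CO (1 atm), K2CO3, THF–H2O (4:1), 50 °C; then aq. HCl to pH 2
Reagents that add atoms: carbon monoxide, [C-]#[O+]; water, O
Why: Palladium-catalysed hydroxycarbonylation proceeds with retention at the vinyl carbon (oxidative addition, CO insertion), so the carboxyl group takes the place of iodine cis to the methyl group; any β-lactone from internal capture would be opened by hydroxide to the same acid.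

**Step 8**
Reactants: 10 (Z)-2-(hydroxymethyl)but-2-enoic acid
Product: 11 (Z)-2-(acetoxymethyl)but-2-enoic acid
Conditions: AcCl (2.5 equiv), CH2Cl2, 0 → 20 °C; then H2O, 20 °C
Reagents that add atoms: acetyl chloride, CC(=O)Cl
Why: O-Acetylation of the primary allylic alcohol without amine base avoids addition–elimination isomerisation of the Z alkene; a mixed anhydride at the carboxyl group is hydrolysed in the aqueous work-up.

**Step 9**
Reactants: 12 2-iodobenzene-1,3-diol; 13 methyl (S)-2-hydroxypropanoate
Product: 15 dimethyl (2R,2'R)-2,2'-[(2-iodo-1,3-phenylene)bis(oxy)]dipropanoate, via mono-lactate ether 14 (not isolated)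
Conditions: 13 (2.2 equiv in all), PPh3 (2.4 equiv), DIAD (2.4 equiv), THF, 0 → 20 °C
Reagents that add atoms: methyl (S)-2-hydroxypropanoate (second molecule of 13), C[C@H](O)C(=O)OC
Why: Double Mitsunobu etherification, in which one phenol oxygen displaces the activated hydroxyl of a first molecule of 13 with inversion to give the mono-ether 14, whose remaining phenol does the same with a second molecule of 13, so that the (S)-lactate gives the (R,R) diether.

**Step 10**
Reactants: 15 dimethyl (2R,2'R)-2,2'-[(2-iodo-1,3-phenylene)bis(oxy)]dipropanoate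
Product: 16 dimethyl (2R,2'R)-2,2'-{[2-(diacetoxy-λ3-iodanyl)-1,3-phenylene]bis(oxy)}dipropanoate
Conditions: NaBO3·4H2O (10 equiv), AcOH, 45 °C
Reagents that add atoms: acetic acid, CC(=O)O; acetic acid (second molecule), CC(=O)O
Why: Perborate oxidation of the aryl iodide in acetic acid is the standard route to aryl-λ3-iodane diacetates, the iodine taking up two acetate ligands from the solvent while the remote stereocentres are not touched.

**Step 11**
Reactants: 16 dimethyl (2R,2'R)-2,2'-{[2-(diacetoxy-λ3-iodanyl)-1,3-phenylene]bis(oxy)}dipropanoate; 11 (Z)-2-(acetoxymethyl)but-2-enoic acid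
Product: 18 dimethyl (2R,2'R)-2,2'-{[2-(bis{[(2Z)-2-(acetoxymethyl)but-2-enoyl]oxy}-λ3-iodanyl)-1,3-phenylene]bis(oxy)}dipropanoate, via mixed acetate carboxylate iodane 17 (not isolated)
Conditions: 11 (2.05 equiv in all), chlorobenzene, 45 °C, 20 mbar (AcOH distilled off)
Reagents that add atoms: (Z)-2-(acetoxymethyl)but-2-enoic acid (second molecule of 11), C/C=C(\C(=O)O)COC(C)=O
Why: Carboxylate ligand exchange at trivalent iodine, one acetate after the other by way of the mixed iodane 17, is driven by removal of the more volatile acetic acid and binds the acid through its carboxylate oxygen only.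

**Step 12**
Reactants: 6 1-{7-[(tert-butyldimethylsilyl)oxy]-2,2-dimethyl-2H-chromen-6-yl}ethan-1-one; 18 dimethyl (2R,2'R)-2,2'-{[2-(bis{[(2Z)-2-(acetoxymethyl)but-2-enoyl]oxy}-λ3-iodanyl)-1,3-phenylene]bis(oxy)}dipropanoate
Product: 20 (2S,3R)-5-acetyl-6-[(tert-butyldimethylsilyl)oxy]-2-(prop-1-en-2-yl)-2,3-dihydro-1-benzofuran-3-yl (2Z)-2-(acetoxymethyl)but-2-enoate, via 3-iodanyl-4-acyloxychroman adduct 19 (not isolated)
Conditions: 18 (1.3 equiv), BF3·OEt2 (2 equiv), 2,6-di-tert-butyl-4-methylpyridine (1.5 equiv), CH2Cl2, −78 → −40 °C; aq. NaHCO3 at −40 °C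
Reagents that add atoms: none
Why: Proposed new method: the BF3-activated aryl-λ3-iodane 18 should add to the electron-rich C3=C4 bond of 6 from one face, iodine going to C3 and one of its own carboxylate ligands going anti to the benzylic C4 (a cation stabilised by the para silyloxy group and the ortho ring oxygen), to give the trans-diequatorial (3S,4R) adduct 19, whose equatorial C3–I bond lies antiperiplanar to the C2–O1 ring bond, so that O1 expels the aryliodanyl nucleofuge from the rear, the C2–O1 bond breaks to the tertiary C2 cation and the hindered pyridine removes a methyl proton to leave the isopropenyl group. The closest known reaction types are the oxidative ring contraction of 1,2-dihydronaphthalenes with chiral aryl-λ3-iodanes (there a ring carbon migrates), the enantioselective dioxygenation of styrenes with the same lactate-based iodanes and the ring contraction of 2,2-dimethylchroman-3-yl sulfonates to 2-isopropenyl-2,3-dihydrobenzofurans by the same oxygen shift. The dihydrofuran ring is closed by an intramolecular SN2 attack of O1 on C3 (3-exo-tet closure to a bicyclic oxiranium ion, then heterolysis of C2–O1), that is, a 1,2-shift of the ring oxygen that contracts the six-membered pyran to the five-membered ring. The C2 stereocentre of the product (old C3) is set by the face selectivity of the chiral iodane followed by stereospecific inversion, and the C3 stereocentre (old C4) by anti opening of the iodonium ion, which together give the trans (2S,3R) ester. The step needs migration of O1 in preference to participation of the C4 ester carbonyl, to aryl or methyl migration and to external substitution: the two methyl groups on C2 secure this, because an axial C4 ester would clash 1,3-diaxially with the axial methyl group (so 19 stays diequatorial, with the ester carbonyl and the methyl groups out of line with C3–I), because they make the cation left by the oxygen shift tertiary and C3 neopentyl-like, and the acyl group on the C4 oxygen damps the push that an aryl shift would need. The acid reacts only as a carboxylate nucleophile and is never activated at its carbonyl group, so that its Z double bond should be kept.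

**Step 13**
Reactants: 20 (2S,3R)-5-acetyl-6-[(tert-butyldimethylsilyl)oxy]-2-(prop-1-en-2-yl)-2,3-dihydro-1-benzofuran-3-yl (2Z)-2-(acetoxymethyl)but-2-enoate
Product: 21 (2S,3R)-5-acetyl-6-hydroxy-2-(prop-1-en-2-yl)-2,3-dihydro-1-benzofuran-3-yl (2Z)-2-(acetoxymethyl)but-2-enoate
Conditions: HF·pyridine, THF, 0 °C
Reagents that add atoms: none
Why: Fluoride cleavage of the aryl silyl ether (activated by the ortho acetyl group) under weakly acidic conditions should leave the benzylic ester, the allylic acetate, the Z alkene and both stereocentres untouched.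

**Compound list**
1 | 1-(2,4-dihydroxyphenyl)ethan-1-one | CC(=O)c1ccc(O)cc1O | starting material
2 | 1-(2,4-dihydroxy-5-iodophenyl)ethan-1-one | CC(=O)c1cc(I)c(O)cc1O | intermediate
3 | 2-methylbut-3-en-2-ol | C=CC(C)(C)O | starting material
4 | 1-{2,4-dihydroxy-5-[(1E)-3-hydroxy-3-methylbut-1-en-1-yl]phenyl}ethan-1-one | CC(=O)c1cc(/C=C/C(C)(C)O)c(O)cc1O | intermediate
5 | 1-(7-hydroxy-2,2-dimethyl-2H-chromen-6-yl)ethan-1-one | CC(=O)c1cc2C=CC(C)(C)Oc2cc1O | intermediate
6 | 1-{7-[(tert-butyldimethylsilyl)oxy]-2,2-dimethyl-2H-chromen-6-yl}ethan-1-one | CC(=O)c1cc2C=CC(C)(C)Oc2cc1O[Si](C)(C)C(C)(C)C | intermediate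
7 | (E)-but-2-enal | C/C=C/C=O | starting material
8 | (Z)-2-iodobut-2-enal | C/C=C(\I)C=O | intermediate
9 | (Z)-2-iodobut-2-en-1-ol | C/C=C(\I)CO | intermediate
10 | (Z)-2-(hydroxymethyl)but-2-enoic acid | C/C=C(\C(=O)O)CO | intermediate
11 | (Z)-2-(acetoxymethyl)but-2-enoic acid | C/C=C(\C(=O)O)COC(C)=O | intermediate
12 | 2-iodobenzene-1,3-diol | Oc1cccc(O)c1I | starting material
13 | methyl (S)-2-hydroxypropanoate | C[C@H](O)C(=O)OC | starting material
14 | methyl (2R)-2-(3-hydroxy-2-iodophenoxy)propanoate | COC(=O)[C@@H](C)Oc1cccc(O)c1I | intermediate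
15 | dimethyl (2R,2'R)-2,2'-[(2-iodo-1,3-phenylene)bis(oxy)]dipropanoate | COC(=O)[C@@H](C)Oc1cccc(O[C@H](C)C(=O)OC)c1I | intermediate
16 | dimethyl (2R,2'R)-2,2'-{[2-(diacetoxy-λ3-iodanyl)-1,3-phenylene]bis(oxy)}dipropanoate | COC(=O)[C@@H](C)Oc1cccc(O[C@H](C)C(=O)OC)c1I(OC(C)=O)OC(C)=O | intermediate
17 | dimethyl (2R,2'R)-2,2'-{[2-(acetoxy{[(2Z)-2-(acetoxymethyl)but-2-enoyl]oxy}-λ3-iodanyl)-1,3-phenylene]bis(oxy)}dipropanoate | COC(=O)[C@@H](C)Oc1cccc(O[C@H](C)C(=O)OC)c1I(OC(C)=O)OC(=O)/C(=C\C)COC(C)=O | intermediate
18 | dimethyl (2R,2'R)-2,2'-{[2-(bis{[(2Z)-2-(acetoxymethyl)but-2-enoyl]oxy}-λ3-iodanyl)-1,3-phenylene]bis(oxy)}dipropanoate | COC(=O)[C@@H](C)Oc1cccc(O[C@H](C)C(=O)OC)c1I(OC(=O)/C(=C\C)COC(C)=O)OC(=O)/C(=C\C)COC(C)=O | intermediate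
19 | (3S,4R)-6-acetyl-7-[(tert-butyldimethylsilyl)oxy]-2,2-dimethyl-3,4-dihydro-2H-chromen-4-yl (2Z)-2-(acetoxymethyl)but-2-enoate carrying at C3 (trans to the ester) the aryl(acyloxy)-λ3-iodanyl group derived from 18 | CC1(C)Oc2cc(O[Si](C)(C)C(C)(C)C)c(C(C)=O)cc2[C@@H](OC(=O)/C(=C\C)COC(C)=O)[C@@H]1I(OC(=O)/C(=C\C)COC(C)=O)c3c(O[C@H](C)C(=O)OC)cccc3O[C@H](C)C(=O)OC | intermediate
20 | (2S,3R)-5-acetyl-6-[(tert-butyldimethylsilyl)oxy]-2-(prop-1-en-2-yl)-2,3-dihydro-1-benzofuran-3-yl (2Z)-2-(acetoxymethyl)but-2-enoate | C=C(C)[C@@H]1Oc2cc(O[Si](C)(C)C(C)(C)C)c(C(C)=O)cc2[C@H]1OC(=O)/C(=C\C)COC(C)=O | intermediate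
21 | (2S,3R)-5-acetyl-6-hydroxy-2-(prop-1-en-2-yl)-2,3-dihydro-1-benzofuran-3-yl (2Z)-2-(acetoxymethyl)but-2-enoate | C=C(C)[C@@H]1Oc2cc(O)c(C(C)=O)cc2[C@H]1OC(=O)/C(=C\C)COC(C)=O | target

**Total step count:** 13

**Longest linear sequence:** 7 steps (7 → 8 → 9 → 10 → 11 → 18 → 20 → 21; steps 5, 6, 7, 8, 11, 12, 13)

**Steps most likely to fail**

1. Step 12 (Proposed new method). What may go wrong:
   - low or reversed facial selectivity of the iodane;
   - participation of the C4 ester carbonyl, or aryl or methyl migration, in place of the oxygen shift;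
   - capture of the tertiary cation by carboxylate instead of proton loss;
   - α-acyloxylation of the acetyl group by the BF3-activated trivalent iodine reagent;
   - ionisation of the benzylic ester of the product with aromatisation to the benzofuran.

   Fallback with known chemistry, from 6: Jacobsen–Katsuki epoxidation with (S,S)-N,N'-bis(3,5-di-tert-butylsalicylidene)cyclohexane-1,2-diaminomanganese chloride, (S,S)-(salen)MnCl, mCPBA and N-methylmorpholine N-oxide in CH2Cl2 at −78 °C should give 1-{(3S,4S)-7-[(tert-butyldimethylsilyl)oxy]-3,4-epoxy-2,2-dimethyl-3,4-dihydro-2H-chromen-6-yl}ethan-1-one F1, with the face selectivity that is well established for 2,2-dimethylchromenes. Opening of F1 at the benzylic C4 with inversion by acid 11 (1.5 equiv, Cs2CO3 0.2 equiv, MeCN, 40 °C) should give (3S,4R)-6-acetyl-7-[(tert-butyldimethylsilyl)oxy]-3-hydroxy-2,2-dimethyl-3,4-dihydro-2H-chromen-4-yl (2Z)-2-(acetoxymethyl)but-2-enoate F2. Triflation of the C3 hydroxyl of F2 (Tf2O, 2,6-di-tert-butyl-4-methylpyridine, CH2Cl2, −78 → 0 °C) should give (3S,4R)-6-acetyl-7-[(tert-butyldimethylsilyl)oxy]-2,2-dimethyl-3-{[(trifluoromethyl)sulfonyl]oxy}-3,4-dihydro-2H-chromen-4-yl (2Z)-2-(acetoxymethyl)but-2-enoate F3, which is not isolated and should undergo in the same flask the known oxygen-shift ring contraction of 2,2-dimethylchroman-3-yl sulfonates with inversion at C3. The route is rejoined at 20.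

2. Step 7. What may go wrong: capture of the acyl-palladium intermediate by the neighbouring hydroxyl (β-lactone, oligoesters), protodeiodination, or erosion of the Z geometry. Fallback from 9: silylation (TBSCl, imidazole, DMF) should give tert-butyl{[(2Z)-2-iodobut-2-en-1-yl]oxy}dimethylsilane F4. Iodine–lithium exchange (tert-butyllithium, 2 equiv, Et2O, −78 °C), which keeps the vinyl geometry, quenching with CO2 and a cold work-up with 1 M HCl to pH 3 should give (Z)-2-{[(tert-butyldimethylsilyl)oxy]methyl}but-2-enoic acid F5; partial loss of the silyl group in the work-up would be harmless, since it only anticipates the next operation. Desilylation with aqueous HF in MeCN rejoins the route at 10.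

3. Step 1. What may go wrong: poor regioselectivity between C3 and C5, and double iodination. Fallback from 1 and 3: acid-catalysed Friedel–Crafts prenylation with ring closure (BF3·OEt2, dioxane, 20 → 50 °C), in which the cationic electrophile prefers the less hindered C5, should give 1-(7-hydroxy-2,2-dimethyl-3,4-dihydro-2H-chromen-6-yl)ethan-1-one F6. Dehydrogenation of F6 with DDQ in benzene at 80 °C rejoins the route at 5 without steps 1 to 3.

**Further compounds**
F1 | step 12 | 1-{(3S,4S)-7-[(tert-butyldimethylsilyl)oxy]-3,4-epoxy-2,2-dimethyl-3,4-dihydro-2H-chromen-6-yl}ethan-1-one | CC1(C)Oc2cc(O[Si](C)(C)C(C)(C)C)c(C(C)=O)cc2[C@@H]3O[C@H]13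
F2 | step 12 | (3S,4R)-6-acetyl-7-[(tert-butyldimethylsilyl)oxy]-3-hydroxy-2,2-dimethyl-3,4-dihydro-2H-chromen-4-yl (2Z)-2-(acetoxymethyl)but-2-enoate | CC1(C)Oc2cc(O[Si](C)(C)C(C)(C)C)c(C(C)=O)cc2[C@@H](OC(=O)/C(=C\C)COC(C)=O)[C@@H]1O
F3 | step 12 | (3S,4R)-6-acetyl-7-[(tert-butyldimethylsilyl)oxy]-2,2-dimethyl-3-{[(trifluoromethyl)sulfonyl]oxy}-3,4-dihydro-2H-chromen-4-yl (2Z)-2-(acetoxymethyl)but-2-enoate | CC1(C)Oc2cc(O[Si](C)(C)C(C)(C)C)c(C(C)=O)cc2[C@@H](OC(=O)/C(=C\C)COC(C)=O)[C@@H]1OS(=O)(=O)C(F)(F)F
F4 | step 7 | tert-butyl{[(2Z)-2-iodobut-2-en-1-yl]oxy}dimethylsilane | C/C=C(\I)CO[Si](C)(C)C(C)(C)C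
F5 | step 7 | (Z)-2-{[(tert-butyldimethylsilyl)oxy]methyl}but-2-enoic acid | C/C=C(\C(=O)O)CO[Si](C)(C)C(C)(C)C
F6 | step 1 | 1-(7-hydroxy-2,2-dimethyl-3,4-dihydro-2H-chromen-6-yl)ethan-1-one | CC(=O)c1cc2CCC(C)(C)Oc2cc1O
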